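The runs are calculated for substances that don't exist, noise included.

In a one-step world, where substrate simply turns into first product, I would follow one molecule and ask for its chance per hour of taking that step. You want a quick number for north and west, and that chance is what I would reckon with. The usual term is an initial rate, pseudo-first-order in substrate if the reagent stays steady under the held gas, which I assume.

common to all: gas 12 mM (held)
- ochre: substrate 0.42 M; temperature −20 °C; run made earlier
- teal: substrate 0.66 M; temperature −5 °C; run made earlier
- north: substrate 0.30 M; at 5 °C until 40 min, from then on at −15 °C; time 3.0 h
- west: substrate 0.30 M; at −15 °C throughout; time 12 h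

- ochre (time / h: first product / %): 1.50: 2.5; 3.00: 4.9; 5.00: 7.0; 6.00: 8.1; 8.00: 9.8
- teal (time / h: first product / %): 0.333: 1.2; 1.00: 6.0; 1.50: 7.9; 2.50: 13.2; 4.00: 18.7

(readings scatter by 0.5 percentage points)

- the winner by amount of first product, in percent of the substrate charged; "neither" if no more than 2 percentage points parts them (north / west / neither)
- how much first product is there at the end, in percent of the substrate charged: north
- how much first product is there at the end, in percent of the substrate charged: west

- at the start none of reagent is dissolved
- steps under discussion: substrate + reagent -> other mono adduct; gas <-> reagent; reagent + other mono adduct -> double product; reagent + first product -> double product; substrate + reagent -> first product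

Dividing a reading by its time, ochre at 3.00 h gives 0.0163 h⁻¹ and teal at 2.50 h gives 0.0528 h⁻¹, a factor of 3.23, and both carry the scatter of 0.5 percentage points. Ochre and teal differ in substrate as well as in temperature, but I assume the step is first order in substrate, so that a share of the charge carries across from one to the other. On that assumption I spread the factor evenly over the degrees from −20 °C to −5 °C, and so I read 0.0242 h⁻¹ at −15 °C: the chance per hour that a substrate molecule becomes first product at that temperature. The same spreading, carried past teal to 5 °C, gives 0.115 h⁻¹. So north, warm for 40 min and cold for the rest of its 3.0 h, reaches about 13.3% by my reckoning.

West, cold for 12 h, has a straight line reaching 29.0%. But molecules meet forks: substrate can also go to other mono adduct, and first product can go on to double product. Ochre's readings bend, for its reading at 8.00 h stands at 0.750 of the straight line through its reading at 3.00 h. I hold that reading as the share for west and get 21.7%.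

The forecast is 11.5% for north and 16.5% for west, with west ahead, treating “the first product as formed and then consumed”. I agree on the winner, since my west leads my north by more than the margin of 2 points. But my west stands 5.2 points above the forecast's and my north 1.8 points above it, so we part further on west than on north.

The flasks give 13.8% for north and 23.6% for west, so west has more.

    substrate + reagent → other mono adduct (k = 11.8 L mol⁻¹ h⁻¹, Ea = 67.0 kJ mol⁻¹)
    gas ⇌ reagent, rate k2*(csat - [reagent]) (kL = 13.8 h⁻¹)
    reagent + other mono adduct → double product (k = 17.9 L mol⁻¹ h⁻¹, Ea = 69.0 kJ mol⁻¹)
    reagent + first product → double product (k = 7.39 L mol⁻¹ h⁻¹, Ea = 45.0 kJ mol⁻¹)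
    substrate + reagent → first product (k = 22.3 L mol⁻¹ h⁻¹, Ea = 65.0 kJ mol⁻¹)
    (constants at 5 °C)

At 12.0 h in west, first product is still being made 3.96 times faster than it is used up, each step taken net. Held against the chance per hour, west stands at 0.813 of its straight line of 29.0%. West read at 5.0 h holds 12.0% of first product, and 0.0242 h⁻¹ over that time gives 12.1%.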